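**Retrosynthetic overview**
- Target ⇐ fluoride desilylation of the TIPS ether of the 5-(hydroxymethyl)-2-acylpyrrole.
- Ketone C(=O)–CH2 bond ⇐ anti-Markovnikov hydroacylation of 15-methylhexadec-1-ene by a 5-(silyloxymethyl)pyrrole-2-carbaldehyde, steered by a traceless N–PPh2 group (the new step).
- Aldehyde ⇐ desymmetrisation (mono-silylation, then MnO2) of 2,5-bis(hydroxymethyl)pyrrole ⇐ pyrrole + 2 CH2O.
- Alkene ⇐ Cu-catalysed sp3–sp3 coupling of 11-bromoundec-1-ene with 4-methylpentylmagnesium bromide.
- Rings: the only ring (pyrrole) is bought as pyrrole; no ring is formed in the route.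

Assumption: the target has no stereocentre and no stereogenic double bond, so "single enantiomer" is met trivially and no stereocontrol is needed.

**Step 1**
Reactants: 1 1-bromo-4-methylpentane; 2 11-bromoundec-1-ene
Product: 4 15-methylhexadec-1-ene, via (4-methylpentyl)magnesium bromide 3 (not isolated)
Conditions: Mg, THF, 50 °C; then 2 (0.8 equiv), Li2CuCl4 (3 mol%), THF, −10 °C → rt
Reagents that add atoms: none
Why: Copper-catalysed Grignard/primary alkyl bromide cross-coupling (Tamura–Kochi type) joins the two sp3 carbons and leaves the terminal alkene untouched; no stereocentre is formed.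

**Step 2**
Reactants: 5 1H-pyrrole
Product: 7 (1H-pyrrole-2,5-diyl)dimethanol, via (1H-pyrrol-2-yl)methanol 6 (not isolated)
Conditions: 37% aq. HCHO (2.2 equiv), K2CO3 (cat.), 5 °C, dark, 60 h
Reagents that add atoms: formaldehyde, C=O
Why: Base-catalysed electrophilic hydroxymethylation (Lederer–Manasse type) occurs at both pyrrole α-positions, and the basic medium prevents azafulvenium formation and oligomerisation of the pyrrolyl carbinols.

**Step 3**
Reactants: 7 (1H-pyrrole-2,5-diyl)dimethanol
Product: 8 [5-({[tri(propan-2-yl)silyl]oxy}methyl)-1H-pyrrol-2-yl]methanol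
Conditions: TIPSCl (1.0 equiv), imidazole (2 equiv), DMF, 0 °C; chromatography on Et3N-deactivated silica, diol and bis-ether recycled
Reagents that add atoms: chlorotri(propan-2-yl)silane, CC(C)[Si](Cl)(C(C)C)C(C)C
Why: Statistical mono-silylation of a symmetric primary diol under standard imidazole silylation conditions gives the mono-ether, and the pyrrole N–H is not silylated by this bulky chloride.

**Step 4**
Reactants: 8 [5-({[tri(propan-2-yl)silyl]oxy}methyl)-1H-pyrrol-2-yl]methanol
Product: 9 5-({[tri(propan-2-yl)silyl]oxy}methyl)-1H-pyrrole-2-carbaldehyde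
Conditions: activated MnO2 (10 equiv), CH2Cl2, rt
Reagents that add atoms: none
Why: MnO2 oxidation of a pyrrolylic (benzylic-type) primary alcohol stops cleanly at the aldehyde and does not affect the TIPS ether.

**Step 5**
Reactants: 9 5-({[tri(propan-2-yl)silyl]oxy}methyl)-1H-pyrrole-2-carbaldehyde
Product: 11 1-(diphenylphosphanyl)-5-({[tri(propan-2-yl)silyl]oxy}methyl)-1H-pyrrole-2-carbaldehyde, via sodium pyrrolide salt 10 (not isolated)
Conditions: NaH (1.1 equiv), THF, 0 °C; then Ph2PCl (1.05 equiv), 0 °C → rt; filtered under Ar, concentrated, used without chromatography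
Reagents that add atoms: chlorodiphenylphosphane, ClP(c1ccccc1)c1ccccc1
Why: The acidic N–H of the 2-formylpyrrole is deprotonated and the anion undergoes nucleophilic substitution at P(III) on nitrogen, as in its routine N-sulfonylation and N-alkylation, because N-attack keeps the pyrrole aromatic.

**Step 6**
Reactants: 11 1-(diphenylphosphanyl)-5-({[tri(propan-2-yl)silyl]oxy}methyl)-1H-pyrrole-2-carbaldehyde; 4 15-methylhexadec-1-ene
Product: 13 16-methyl-1-[5-({[tri(propan-2-yl)silyl]oxy}methyl)-1H-pyrrol-2-yl]heptadecan-1-one, via N-phosphanyl ketone 12 (not isolated)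
Conditions: [Rh(coe)2Cl]2 (2.5 mol%), 4 (1.5 equiv), toluene, 70 °C, Ar; then MeOH, K2CO3 (20 mol%), rt
Reagents that add atoms: none
Why: Proposed new method: a traceless N-phosphanyl directing group for formyl C–H activation, in which Rh(I) bound to the N–PPh2 phosphorus inserts into the neighbouring aldehyde C–H to give a five-membered P,C(acyl)-rhodacycle hydride that resists decarbonylation, the 1-alkene inserts into Rh–H in the anti-Markovnikov sense to a primary alkyl, C–C reductive elimination gives the linear ketone, and the azolide-type P–N bond is then cleaved by base-catalysed methanolysis; the closest known reaction type is chelation-assisted Rh-catalysed intermolecular alkene hydroacylation (2-phosphinobenzaldehydes, β-thioaldehydes, picolyl-imine auxiliaries) combined with N–PR2-directed C–H activation of indoles, and no stereocentre is formed.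

**Step 7**
Reactants: 13 16-methyl-1-[5-({[tri(propan-2-yl)silyl]oxy}methyl)-1H-pyrrol-2-yl]heptadecan-1-one
Product: 14 1-[5-(hydroxymethyl)-1H-pyrrol-2-yl]-16-methylheptadecan-1-one
Conditions: TBAF (1.2 equiv), THF, 0 °C → rt; aqueous work-up
Reagents that add atoms: none
Why: Fluoride-mediated desilylation, driven by Si–F bond formation, frees the primary alcohol under non-acidic conditions that leave the acylpyrrole carbinol and the ketone intact.

**Compound list**
1 | 1-bromo-4-methylpentane | CC(C)CCCBr | starting material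
2 | 11-bromoundec-1-ene | C=CCCCCCCCCCBr | starting material
3 | (4-methylpentyl)magnesium bromide | CC(C)CCC[Mg]Br | intermediate
4 | 15-methylhexadec-1-ene | C=CCCCCCCCCCCCCC(C)C | intermediate
5 | 1H-pyrrole | c1cc[nH]c1 | starting material
6 | (1H-pyrrol-2-yl)methanol | OCc1ccc[nH]1 | intermediate
7 | (1H-pyrrole-2,5-diyl)dimethanol | OCc1ccc(CO)[nH]1 | intermediate
8 | [5-({[tri(propan-2-yl)silyl]oxy}methyl)-1H-pyrrol-2-yl]methanol | OCc1ccc(CO[Si](C(C)C)(C(C)C)C(C)C)[nH]1 | intermediate
9 | 5-({[tri(propan-2-yl)silyl]oxy}methyl)-1H-pyrrole-2-carbaldehyde | O=Cc1ccc(CO[Si](C(C)C)(C(C)C)C(C)C)[nH]1 | intermediate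
10 | sodium 2-formyl-5-({[tri(propan-2-yl)silyl]oxy}methyl)pyrrol-1-ide | [Na+].O=Cc1ccc(CO[Si](C(C)C)(C(C)C)C(C)C)[n-]1 | intermediate
11 | 1-(diphenylphosphanyl)-5-({[tri(propan-2-yl)silyl]oxy}methyl)-1H-pyrrole-2-carbaldehyde | O=Cc1ccc(CO[Si](C(C)C)(C(C)C)C(C)C)n1P(c2ccccc2)c3ccccc3 | intermediate
12 | 1-[1-(diphenylphosphanyl)-5-({[tri(propan-2-yl)silyl]oxy}methyl)-1H-pyrrol-2-yl]-16-methylheptadecan-1-one | CC(C)CCCCCCCCCCCCCCC(=O)c1ccc(CO[Si](C(C)C)(C(C)C)C(C)C)n1P(c2ccccc2)c3ccccc3 | intermediate
13 | 16-methyl-1-[5-({[tri(propan-2-yl)silyl]oxy}methyl)-1H-pyrrol-2-yl]heptadecan-1-one | CC(C)CCCCCCCCCCCCCCC(=O)c1ccc(CO[Si](C(C)C)(C(C)C)C(C)C)[nH]1 | intermediate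
14 | 1-[5-(hydroxymethyl)-1H-pyrrol-2-yl]-16-methylheptadecan-1-one (achiral) | CC(C)CCCCCCCCCCCCCCC(=O)c1ccc(CO)[nH]1 | target

**Totals**
Total step count: 7. Longest linear sequence: 6 steps (steps 2–7, from pyrrole); step 1 is the convergent side branch.

**Three steps most likely to fail**

Step 6 (the proposed new hydroacylation). Risks: every substrate molecule carries a phosphine and may over-ligate rhodium, the Rh–H may isomerise the terminal alkene, and the P–N bond may cleave early. The fallback uses only known chemistry, sets out from alkene 4 and aldehyde 9 (step 5 is then not needed) and comes back at 13. Radical anti-Markovnikov hydrobromination of 4 (HBr, dibenzoyl peroxide, hexane) gives 1-bromo-15-methylhexadecane F1. Magnesium in THF converts it into (15-methylhexadecyl)magnesium bromide F2. Addition of 2.2 equiv of this Grignard reagent to 9 at −78 → 0 °C, where the first equivalent deprotonates N–H, gives racemic 16-methyl-1-[5-({[tri(propan-2-yl)silyl]oxy}methyl)-1H-pyrrol-2-yl]heptadecan-1-ol F3. MnO2 in CH2Cl2 oxidises this pyrrolylic carbinol to ketone 13, which removes the transient stereocentre.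

Step 5 (N-phosphanylation). Risks: O- versus N-attack of the ambident formylpyrrolide, a nitrogen flanked by two substituents, and a moisture-sensitive P–N bond. The fallback sets out from aldehyde 9 (with alkene 4) and comes back at 13. It drops the covalent directing group in favour of a catalytic transient aldimine: 9, 4, 2-amino-3-picoline (40 mol%), RhCl(PPh3)3 (5 mol%), benzoic acid (10 mol%), toluene, 130 °C. Aldehyde 9 condenses to (E)-N-(3-methylpyridin-2-yl)-1-[5-({[tri(propan-2-yl)silyl]oxy}methyl)-1H-pyrrol-2-yl]methanimine F4. Pyridine-chelated C–H activation and alkene insertion give N-(3-methylpyridin-2-yl)-16-methyl-1-[5-({[tri(propan-2-yl)silyl]oxy}methyl)-1H-pyrrol-2-yl]heptadecan-1-imine F5, which the water of condensation hydrolyses in the flask to 13.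

Step 3 (statistical mono-silylation). Risks: yield capped near 50% per pass and an acid-sensitive, electron-rich carbinol on silica. The fallback sets out from diol 7 and comes back at 9, bypassing 8, by reversing the order and desymmetrising electronically. Limited activated MnO2 (4–5 equiv, acetone, 0 °C) oxidises one carbinol to 5-(hydroxymethyl)-1H-pyrrole-2-carbaldehyde F6, whose formyl group deactivates the ring towards a second oxidation. TIPSCl/imidazole in DMF then silylates the remaining alcohol to give 9.

**Further compounds**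
F1 | step 6 | 1-bromo-15-methylhexadecane | CC(C)CCCCCCCCCCCCCCBr
F2 | step 6 | (15-methylhexadecyl)magnesium bromide | CC(C)CCCCCCCCCCCCCC[Mg]Br
F3 | step 6 | rac-16-methyl-1-[5-({[tri(propan-2-yl)silyl]oxy}methyl)-1H-pyrrol-2-yl]heptadecan-1-ol | CC(C)CCCCCCCCCCCCCCC(O)c1ccc(CO[Si](C(C)C)(C(C)C)C(C)C)[nH]1
F4 | step 5 | (E)-N-(3-methylpyridin-2-yl)-1-[5-({[tri(propan-2-yl)silyl]oxy}methyl)-1H-pyrrol-2-yl]methanimine | Cc1cccnc1/N=C/c1ccc(CO[Si](C(C)C)(C(C)C)C(C)C)[nH]1
F5 | step 5 | N-(3-methylpyridin-2-yl)-16-methyl-1-[5-({[tri(propan-2-yl)silyl]oxy}methyl)-1H-pyrrol-2-yl]heptadecan-1-imine (E/Z mixture) | CC(C)CCCCCCCCCCCCCCC(=Nc1ncccc1C)c1ccc(CO[Si](C(C)C)(C(C)C)C(C)C)[nH]1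
F6 | step 3 | 5-(hydroxymethyl)-1H-pyrrole-2-carbaldehyde | O=Cc1ccc(CO)[nH]1
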